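## Analysis of the target

The target 25 is a daucane ester built on a hydroazulene. A cycloheptene ring, numbered here C1(CH3)=C2–C3–C4(CH3)–C5(H)–C6(O-aroyl)–C7, is trans-fused along C4–C5 to a cyclopentane C4–C5–C8(OH)(i-Pr)–C9–C10(OH), and these locants are used for every intermediate. Five stereocentres are present on directly connected carbons (C10–C4–C5–C6, with C8 on C5), 4R,5S,6S,8R,10S: the angular methyl on the quaternary C4 is trans to H5, the tertiary C8 hydroxyl is cis to that methyl, the secondary C10 hydroxyl is trans to it, and the C6 ester oxygen is cis to H5, so that H5 and H6 are anti. The sensitive groups are the C1=C2 alkene (β,γ to C6, so it can slip into conjugation whenever C6 is a ketone), the tertiary C8 hydroxyl (dehydration, retro-aldol), the 4-hydroxybenzoate (acyl migration, or β-elimination once C8 is a carbonyl) and the free phenol. The synthesis is hard because a quaternary carbon sits in the middle of the stereochemical array in a flexible seven-membered ring, the trans ring fusion is not an automatic outcome, and three hydroxyls must be told apart: one acylated, one tertiary, and one secondary alcohol that has to be set against the steric bias of the angular methyl. The plan rests on the fact that C4 and C5 are the β- and α-carbons of a C6 carbonyl and carry, trans to each other, the two arms of the cyclopentane (C10 on C4, C8 on C5). The achiral dienone 6 already holds both methyl groups, the skipped alkene and the C6 oxygen, so conjugate addition at C4 followed by enolate trapping at C5 installs both arms and two ring stereocentres in one operation. The last carbon–carbon bond, C8–C9, then follows from an aldol closure between an acetyl group on C4 and an isobutyryl group on C5.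

## Retrosynthetic reasoning

**25 ⇐ 24.** Only the aryl O–Si bond is cut. The phenol stays masked to the end because the ester is introduced early and must pass through base, oxidant and hydride. A silyl ether is chosen because it can be removed under buffered, nearly neutral conditions that leave the ester, the alkene and the two free hydroxyls alone.

**24 ⇐ 23.** The C10–H bond is disconnected, tracing the secondary alcohol to the C10 ketone. Attack from the open face, anti to the angular methyl, would give the wrong epimer. The forward step therefore has to deliver hydride from the face of the C8 hydroxyl, and a C10 ketone beside a free tertiary C8 hydroxyl is exactly what an aldol closure leaves.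

**23 ⇐ 22.** The C8–C9 bond is cut (aldol retron C10=O / C9 / C8–OH). It is the only cyclopentane bond not attached to the seven-membered ring, so cutting it leaves both arms as plain carbonyl groups, acetyl on C4 and isobutyryl on C5. The forward reaction must use the kinetic methyl-ketone enolate and place the isopropyl group on the face of H5. The C6 oxygen must already be an ester here, since a C6 ketone would make C5 the central carbon of a β-diketone.

**22 ⇐ 21 ⇐ 20 ⇐ 19.** These are functional-group changes only: acetyl from vinyl (Wacker retron), the C8 ketone from the C8 carbinol, vinyl from 1-silylvinyl. The 1-silylvinyl group is the acetyl equivalent that a catalytic conjugate addition can deliver to a fully substituted β-carbon. The order (desilylate, oxidise C8, oxidise the vinyl group) keeps a free hydroxyl out of the palladium step and exposes the 1,4-diketone to nothing but the aldol.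

**19 ⇐ 15 + 18.** The ester C–O bond is cut at the stage where only two hydroxyls exist and differ strongly in hindrance. Later, two secondary hydroxyls (C6, C10) would compete. Acid 18 comes from 16 by silylation through 17.

**15 ⇐ 13 (through 14).** The C6–H bond is disconnected. The C8 hydroxyl left by the aldol addition is used as the control element through chelate 14, so a stereocentre that is later erased pays for the C6 stereocentre.

**13 ⇐ 6 + 9 + 10 (through 11 and 12).** Two carbon–carbon bonds, C4–C10 and C5–C8, are cut at the β- and α-carbons of the C6 ketone. This is the largest simplification available: three achiral components, no protecting groups, and a seven-membered ring that needs no further carbon. The forward step must set C4 by catalyst control and C5 trans to it by substrate control.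

**9 ⇐ 7 + 8.** The C–Al bond is traced to hydroalumination of the silylalkyne.

**6 ⇐ 5 ⇐ 4 ⇐ 3 ⇐ 2 ⇐ 1.** The dienone is traced to a six-membered aromatic ring by removing the carbon that becomes C5: enone from β-chloro ketone, from siloxycyclopropane, from silyl enol ether, from aryl silyl ether. The substitution pattern of 1 maps directly onto 6. Reduction of the aryl silyl ether gives the skipped diene and the regiodefined enol ether at once, whereas enolising a free β,γ-unsaturated ketone would go towards the doubly activated methylene and give the wrong enol ether.

## Alternatives that were turned down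

Alternative 1: The seven-membered ring is disconnected at C1–C7 and C3–C4, a formal [4+3] union of the ethoxydiene 2-(1-ethoxyvinyl)-3-methylcyclopent-2-en-1-one A1 with the vinylcarbene derived from methyl 2-diazobut-3-enoate A2.
- Forward key step: the chiral dirhodium tetracarboxylate Rh2(S-DOSP)4 A3, dirhodium tetrakis[(S)-N-(4-dodecylbenzenesulfonyl)prolinate] with divalent rhodium, would turn diazo ester A2 into the vinylcarbenoid, which cyclopropanates the ethoxyvinyl group of cyclopentenone A1. Cope rearrangement of the cis-divinylcyclopropane would then give the bicyclic ethoxy dienoate A4.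
- For: one asymmetric step under catalyst A3 gives the whole hydroazulene with the quaternary C4, the C6 oxygen and the C1=C2 alkene. On ring construction this is stronger than the chosen route, which still has to close the five-membered ring.
- Against: the Cope terminus C4 is the fully substituted β-carbon of the enone in A1, so the quaternary centre must form in the sigmatropic step. A4 carries an ester where C1 needs a methyl group and has no oxygen at C10, which would have to be introduced next to the quaternary carbon. C5 is sp2 in A4, so the trans ring fusion rests on a late reduction whose outcome is not assured, and the isopropyl group must still be added to C8 with facial control.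
- Comparison: the chosen strategy gives up the one-step bicycle but places every oxygen (C6, C8, C10) and both methyl groups correctly from the start. It also sets the trans relation at C4/C5 in the step that makes the quaternary centre.

Alternative 2: The C4–C5 bond is disconnected as the product of a 1,2-shift. This turns the hydroazulene into a decalin that comes from a Diels–Alder reaction of thymoquinone A5 with isoprene A6.
- Forward key step: in the rearrangement substrate, C6 (ring fusion) carries a hydroxyl and C5 a mesylate. On deprotonation with an alkoxide base, or on Lewis-acid activation, the C4–C6 bond antiperiplanar to C5–O migrates to C5, the mesylate leaves and C6 becomes a ketone. One six-membered ring contracts and the other expands, giving the keto bis-silyl ether A7.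
- For: all fifteen skeletal carbons come from the two bulk chemicals A5 and A6 in the first step. The shift is stereospecific (retention at C4, inversion at C5), so the trans fusion is transferred and not created, and C8 and C10 already carry oxygen. On raw-material cost and on the security of the ring-fusion stereochemistry it is at least as strong as the chosen route.
- Against: the cycloaddition must select the methyl-bearing alkene of quinone A5, the right orientation of diene A6 and one enantiomer. Many stereocontrolled redox steps lie between it and the shift: angular hydroxylation at C6, a silylated tertiary carbinol at C8, and reduction and mesylation of C5 between two fully substituted carbons, all with the geometry the migration needs. The C6–C7 bond can migrate in competition, and fragmentation or elimination of the hindered mesylate is possible. A7 still needs C6 reduction, acylation and deprotection.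
- Comparison: the chosen route reaches a comparable C6 ketone in fewer steps and takes its absolute configuration from a catalyst. It pays with a less rigid substrate for the C6 reduction, which is answered by chelation control.

Alternative 3: The C6–C7 bond is disconnected. The cycloheptene is traced to a tetrahydropyran (oxygen bridging C2 and C6) with an isopropenyl group on C2 (C1 with its methyl, C7 as the CH2) and a tributylstannyl group on C6, fused to the finished cyclopentane.
- Forward key step: tin–lithium exchange with an alkyllithium gives the α-alkoxy carbanion at C6. It bonds to C7 while the allylic O–C2 bond breaks ([2,3] Wittig–Still shift), giving the C6 alkoxide, the C1=C2 alkene and the carbocycle, alcohol A8.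
- For: C6 never passes through a ketone, so neither the conjugation problem nor a C6 reduction arises, and the C6 configuration follows from the stannane by a concerted shift. On these points it is stronger than the chosen route.
- Against: the whole stereochemical burden (quaternary C4, tertiary C8, C10 and a 2,6-disubstituted pyran with a defined α-alkoxystannane) must be carried through a long linear sequence before the key step. The shift must form the ring alkene through a strained bicyclic transition state and competes with the [1,2] shift. Tin is stoichiometric. Alcohol A8 still needs acylation and removal of two silyl groups.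
- Comparison: the chosen route is shorter, convergent in three simple components and catalytic in its source of chirality. It accepts a transient β,γ-enone, which is reduced in the step after it is formed.

Key step: step 7

Remark: which enantiomer of the imidazolinium salt gives the 4R adduct cannot be deduced from structure; the matching enantiomer (both derive from 1,2-diphenylethylenediamine) is assumed to be used.
Remark: the aldol adduct is assumed to form mainly as the anti (8R) diastereomer, on which step 8 relies.
Remark: CIP descriptors are given in the target numbering; at C4 and C5 they change between intermediates because substituent ranking changes, not because the centres are inverted.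

## Route

Step 1
Reactants: 1 2,5-dimethylphenol
Product: 2 tert-butyl(2,5-dimethylphenoxy)dimethylsilane
Conditions: TBSCl, imidazole, DMF, rt
Reagents that add atoms: tert-butylchlorodimethylsilane, CC(C)(C)[Si](C)(C)Cl
Why: O-silylation of a phenol; the bulky silyl ether should survive dissolving-metal reduction and decides which enol ether the next step delivers.

Step 2
Reactants: 2 tert-butyl(2,5-dimethylphenoxy)dimethylsilane
Product: 3 tert-butyl[(2,5-dimethylcyclohexa-1,4-dien-1-yl)oxy]dimethylsilane
Conditions: Li, NH3 (l), THF, t-BuOH, −78 → −33 °C; NH4Cl
Reagents that add atoms: none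
Why: Birch reduction of an aryl silyl ether; protonation at the two unsubstituted positions ortho and meta to oxygen keeps oxygen and both methyl groups on double bonds, so the silyl enol ether is formed as the single tetrasubstituted regioisomer beside the skipped trisubstituted alkene.

Step 3
Reactants: 3 tert-butyl[(2,5-dimethylcyclohexa-1,4-dien-1-yl)oxy]dimethylsilane
Product: 4 rac-tert-butyl[(3,6-dimethylbicyclo[4.1.0]hept-3-en-1-yl)oxy]dimethylsilane (cis-fused)
Conditions: Et2Zn, CH2I2, CH2Cl2, 0 °C → rt
Reagents that add atoms: diiodomethane, ICI
Why: Simmons–Smith cyclopropanation; the electrophilic zinc carbenoid should select the electron-rich silyl enol ether over the trisubstituted alkene, and the racemic stereocentres are erased in the next two steps.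

Step 4
Reactants: 4 rac-tert-butyl[(3,6-dimethylbicyclo[4.1.0]hept-3-en-1-yl)oxy]dimethylsilane
Product: 5 rac-6-chloro-3,6-dimethylcyclohept-3-en-1-one
Conditions: FeCl3, DMF, 0 °C → rt
Reagents that add atoms: iron trichloride, Cl[Fe](Cl)Cl
Why: FeCl3-mediated oxidative ring expansion of a siloxycyclopropane; one-electron oxidation by trivalent iron opens the internal cyclopropane bond to the ring-enlarged tertiary β-keto radical, which takes chlorine from a second FeCl3.

Step 5
Reactants: 5 rac-6-chloro-3,6-dimethylcyclohept-3-en-1-one
Product: 6 3,6-dimethylcyclohepta-2,5-dien-1-one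
Conditions: NaOAc, MeOH, 0 °C → rt
Reagents that add atoms: none
Why: E1cB loss of HCl from the tertiary β-chloro ketone through the enolate on the new CH2 (C5 of the target) gives the conjugated C4=C5 bond; the weak base at low temperature is chosen so that the skipped C1=C2 alkene is not pulled into conjugation.

Step 6
Reactants: 7 ethynyltrimethylsilane; 8 diisobutylaluminium hydride
Product: 9 diisobutyl[1-(trimethylsilyl)vinyl]aluminium (used as its solution)
Conditions: hexanes/THF, 55 °C
Reagents that add atoms: none
Why: hydroalumination of a silylalkyne; aluminium goes to the silicon-bearing carbon, where the carbon–metal bond is stabilised by silicon, and the terminal position makes alkene geometry irrelevant.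

Step 7
Reactants: 6 3,6-dimethylcyclohepta-2,5-dien-1-one; 9 diisobutyl[1-(trimethylsilyl)vinyl]aluminium; 10 isobutyraldehyde
Product: 13 (4R,5R,8R)-5-(1-hydroxy-2-methylpropyl)-1,4-dimethyl-4-[1-(trimethylsilyl)vinyl]cyclohept-1-en-6-one, via aluminium enolate 11 (not isolated), via lithium aluminate 12 (not isolated)
Conditions: Cu(OTf)2 (5 mol %), chiral N-(2-sulfonatophenyl) 4,5-diphenylimidazolinium salt (5 mol %), THF, −30 → 0 °C; MeLi, −78 °C; i-PrCHO, −78 °C; aq. NH4Cl
Reagents that add atoms: none
Why: The alane reduces divalent copper to monovalent copper and deprotonates the imidazolinium salt, and Al-to-Cu transmetalation gives a sulfonate-bridged NHC–copper vinyl species. This adds to C4, the only conjugated position (π-complex, trivalent copper enolate, reductive elimination), forming C4–C10 and the quaternary centre and releasing aluminium enolate 11. The closest known reaction type is the NHC–copper-catalysed enantioselective conjugate addition of silyl-substituted vinylaluminium reagents to β-methyl cyclic enones, combined here with aluminate-activated aldol trapping of the enolate. MeLi turns 11 into the more nucleophilic aluminate 12, which adds to 10 through a closed six-membered Zimmerman–Traxler transition state and forms C5–C8. No ring is closed in this step. C4 (R) is set by the chiral catalyst, which selects the enone face; C5 (R in 13) is set by the substrate, because the aldehyde approaches the enolate face opposite the bulky silylvinyl group and beside the small methyl; C8 (R, anti adduct) should follow from the ring-locked E-enolate with isopropyl equatorial in the chair. The step needs 1,4- over 1,2-addition and vinyl over isobutyl transfer, which the copper catalyst and the higher transfer aptitude of the sp2 ligand secure. It also needs the enolate regiochemistry to hold, which it should because the enolate is made by the addition itself and trapped at −78 °C before proton transfer from C7 can occur.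

Step 8
Reactants: 13 (4R,5R,8R)-5-(1-hydroxy-2-methylpropyl)-1,4-dimethyl-4-[1-(trimethylsilyl)vinyl]cyclohept-1-en-6-one
Product: 15 (4R,5S,6S,8R)-5-(1-hydroxy-2-methylpropyl)-1,4-dimethyl-4-[1-(trimethylsilyl)vinyl]cyclohept-1-en-6-ol, via diethylboron chelate 14 (not isolated)
Conditions: Et2BOMe, THF/MeOH (4:1), −78 °C; NaBH4, −78 → −40 °C; AcOH; MeOH co-evaporation
Reagents that add atoms: none
Why: Narasaka–Prasad syn reduction; in the half-chair boron chelate of the anti aldol adduct the C4 substituent on C5 and the isopropyl group on C8 are both equatorial, and axial hydride attack gives the 1,3-syn diol with H6 anti to H5 (6S). The cold, nearly neutral medium should leave the β,γ-alkene in place, and after this step no carbonyl flanks C7.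

Step 9
Reactants: 16 4-hydroxybenzoic acid
Product: 18 4-(triisopropylsilyloxy)benzoic acid, via bis-silyl compound 17 (not isolated)
Conditions: TIPSCl, imidazole, DMF, rt; K2CO3, THF/MeOH/H2O, rt; aq. HCl to pH 4
Reagents that add atoms: chlorotriisopropylsilane, CC(C)[Si](Cl)(C(C)C)C(C)C
Why: exhaustive silylation followed by selective hydrolysis of the labile silyl ester; the aryl triisopropylsilyl ether should tolerate the mild carbonate.

Step 10
Reactants: 15 (4R,5S,6S,8R)-5-(1-hydroxy-2-methylpropyl)-1,4-dimethyl-4-[1-(trimethylsilyl)vinyl]cyclohept-1-en-6-ol; 18 4-(triisopropylsilyloxy)benzoic acid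
Product: 19 (4R,5R,6S,8R)-5-(1-hydroxy-2-methylpropyl)-1,4-dimethyl-4-[1-(trimethylsilyl)vinyl]cyclohept-1-en-6-yl 4-(triisopropylsilyloxy)benzoate
Conditions: EDC·HCl, DMAP, CH2Cl2, 0 °C → rt
Reagents that add atoms: none
Why: Steglich esterification; the ring carbinol at C6 should be acylated in preference to the C8 carbinol, which lies between the isopropyl methine and C5 next to the quaternary C4.

Step 11
Reactants: 19 (4R,5R,6S,8R)-5-(1-hydroxy-2-methylpropyl)-1,4-dimethyl-4-[1-(trimethylsilyl)vinyl]cyclohept-1-en-6-yl 4-(triisopropylsilyloxy)benzoate
Product: 20 (4S,5R,6S,8R)-5-(1-hydroxy-2-methylpropyl)-1,4-dimethyl-4-vinylcyclohept-1-en-6-yl 4-(triisopropylsilyloxy)benzoate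
Conditions: CF3CO2H, CH2Cl2, 0 °C
Reagents that add atoms: none
Why: protodesilylation of a vinylsilane; ipso-protonation at C10 gives the β-silyl-stabilised cation and loss of the silyl group leaves the vinyl group. Short contact at 0 °C is chosen to spare the ring alkene, the ester and the aryl silyl ether.

Step 12
Reactants: 20 (4S,5R,6S,8R)-5-(1-hydroxy-2-methylpropyl)-1,4-dimethyl-4-vinylcyclohept-1-en-6-yl 4-(triisopropylsilyloxy)benzoate
Product: 21 (4S,5S,6S)-5-isobutyryl-1,4-dimethyl-4-vinylcyclohept-1-en-6-yl 4-(triisopropylsilyloxy)benzoate
Conditions: Dess–Martin periodinane, CH2Cl2, 0 °C → rt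
Reagents that add atoms: none
Why: Dess–Martin oxidation of the hindered C8 carbinol without base, so that the new β-aroyloxy ketone should not eliminate; the C8 stereocentre, having served in step 8, is erased.

Step 13
Reactants: 21 (4S,5S,6S)-5-isobutyryl-1,4-dimethyl-4-vinylcyclohept-1-en-6-yl 4-(triisopropylsilyloxy)benzoate
Product: 22 (4R,5S,6S)-4-acetyl-5-isobutyryl-1,4-dimethylcyclohept-1-en-6-yl 4-(triisopropylsilyloxy)benzoate
Conditions: PdCl2 (10 mol %), CuCl, O2 (1 atm), DMF/H2O (7:1), rt
Reagents that add atoms: water, O
Why: Tsuji–Wacker oxidation of a γ,δ-unsaturated ketone to a 1,4-diketone; divalent palladium activates only the monosubstituted vinyl group and water adds at its internal carbon, while the trisubstituted ring alkene should stay untouched.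

Step 14
Reactants: 22 (4R,5S,6S)-4-acetyl-5-isobutyryl-1,4-dimethylcyclohept-1-en-6-yl 4-(triisopropylsilyloxy)benzoate
Product: 23 trans-fused (4R,5S,6S,8R)-8-hydroxy-8-isopropyl-1,4-dimethyl-10-oxo hydroazulene 6-[4-(triisopropylsilyloxy)benzoate] (C10 ketone, tertiary C8–OH cis to the angular methyl)
Conditions: LiN(SiMe3)2, THF, −78 → −40 °C; AcOH, −78 °C
Reagents that add atoms: none
Why: intramolecular aldol addition of the kinetic methyl-ketone enolate (C9) to the C8 ketone, the ring closure of 1,4-diketone cyclopentannulations stopped at the aldol stage by a cold aprotic quench. The ring is trans-fused because the two arms are trans, and C9 should add to the face of C8 that places isopropyl beside H5 and the alkoxide beside C6, away from the aroyloxy-bearing carbon (8R).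

Step 15
Reactants: 23 trans-fused (4R,5S,6S,8R) C10 ketone
Product: 24 (4R,5S,6S,8R,10S)-8,10-dihydroxy-8-isopropyl-1,4-dimethyl hydroazulene 6-[4-(triisopropylsilyloxy)benzoate] (silyl-protected target)
Conditions: Me4NBH(OAc)3, MeCN/AcOH, −20 °C → rt
Reagents that add atoms: none
Why: Evans–Saksena reduction; the tertiary C8 hydroxyl exchanges onto boron and delivers hydride within the molecule to the same face of C10, overriding the angular methyl and giving the C10 alcohol trans to the C8 hydroxyl (10S).

Step 16
Reactants: 24 silyl-protected target
Product: 25 target
Conditions: Bu4NF, AcOH, THF, 0 °C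
Reagents that add atoms: none
Why: fluoride cleavage of the aryl silyl ether; buffering with AcOH should prevent acyl migration or ester cleavage by phenoxide or alkoxide.

## Compound list

1 | 2,5-dimethylphenol | Cc1ccc(C)c(O)c1 | starting material
2 | tert-butyl(2,5-dimethylphenoxy)dimethylsilane | Cc1ccc(C)c(O[Si](C)(C)C(C)(C)C)c1 | intermediate
3 | tert-butyl[(2,5-dimethylcyclohexa-1,4-dien-1-yl)oxy]dimethylsilane | CC1=CCC(C)=C(O[Si](C)(C)C(C)(C)C)C1 | intermediate
4 | rac-tert-butyl[(3,6-dimethylbicyclo[4.1.0]hept-3-en-1-yl)oxy]dimethylsilane, cis-fused, racemate with one enantiomer drawn | CC1=CC[C@]2(C)C[C@]2(O[Si](C)(C)C(C)(C)C)C1 | intermediate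
5 | rac-6-chloro-3,6-dimethylcyclohept-3-en-1-one (racemate) | CC1=CCC(C)(Cl)CC(=O)C1 | intermediate
6 | 3,6-dimethylcyclohepta-2,5-dien-1-one (achiral) | CC1=CCC(C)=CC(=O)C1 | intermediate
7 | ethynyltrimethylsilane | C#C[Si](C)(C)C | starting material
8 | diisobutylaluminium hydride | CC(C)C[AlH]CC(C)C | starting material
9 | diisobutyl[1-(trimethylsilyl)vinyl]aluminium | C=C([Si](C)(C)C)[Al](CC(C)C)CC(C)C | intermediate
10 | isobutyraldehyde | CC(C)C=O | starting material
11 | (4R)-diisobutylaluminium enolate of the conjugate adduct, C5=C6(OAl), not isolated | CC1=CC[C@@](C)(C(=C)[Si](C)(C)C)C=C(O[Al](CC(C)C)CC(C)C)C1 | intermediate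
12 | lithium (4R)-enolato(methyl)diisobutylaluminate, not isolated | [Li+].CC1=CC[C@@](C)(C(=C)[Si](C)(C)C)C=C(O[Al-](C)(CC(C)C)CC(C)C)C1 | intermediate
13 | (4R,5R,8R)-5-(1-hydroxy-2-methylpropyl)-1,4-dimethyl-4-[1-(trimethylsilyl)vinyl]cyclohept-1-en-6-one (anti aldol; C5 arm trans to the silylvinyl group) | CC1=CC[C@@](C)(C(=C)[Si](C)(C)C)[C@@H](C(=O)C1)[C@@H](C(C)C)O | intermediate
14 | O8-diethylboryl derivative of 13, boron chelated to the C6 carbonyl, not isolated | CC1=CC[C@@](C)(C(=C)[Si](C)(C)C)[C@@H](C(=O)C1)[C@@H](C(C)C)OB(CC)CC | intermediate
15 | (4R,5S,6S,8R)-5-(1-hydroxy-2-methylpropyl)-1,4-dimethyl-4-[1-(trimethylsilyl)vinyl]cyclohept-1-en-6-ol (syn-1,3-diol) | CC1=CC[C@@](C)(C(=C)[Si](C)(C)C)[C@@H]([C@@H](O)C1)[C@@H](C(C)C)O | intermediate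
16 | 4-hydroxybenzoic acid | OC(=O)c1ccc(O)cc1 | starting material
17 | triisopropylsilyl 4-(triisopropylsilyloxy)benzoate, not isolated | CC(C)[Si](C(C)C)(C(C)C)OC(=O)c1ccc(O[Si](C(C)C)(C(C)C)C(C)C)cc1 | intermediate
18 | 4-(triisopropylsilyloxy)benzoic acid | CC(C)[Si](C(C)C)(C(C)C)Oc1ccc(cc1)C(O)=O | intermediate
19 | (4R,5R,6S,8R)-5-(1-hydroxy-2-methylpropyl)-1,4-dimethyl-4-[1-(trimethylsilyl)vinyl]cyclohept-1-en-6-yl 4-(triisopropylsilyloxy)benzoate | CC1=CC[C@@](C)(C(=C)[Si](C)(C)C)[C@@H]([C@@H](OC(=O)c2ccc(O[Si](C(C)C)(C(C)C)C(C)C)cc2)C1)[C@@H](C(C)C)O | intermediate
20 | (4S,5R,6S,8R)-5-(1-hydroxy-2-methylpropyl)-1,4-dimethyl-4-vinylcyclohept-1-en-6-yl 4-(triisopropylsilyloxy)benzoate | CC1=CC[C@@](C)(C=C)[C@@H]([C@@H](OC(=O)c2ccc(O[Si](C(C)C)(C(C)C)C(C)C)cc2)C1)[C@@H](C(C)C)O | intermediate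
21 | (4S,5S,6S)-5-isobutyryl-1,4-dimethyl-4-vinylcyclohept-1-en-6-yl 4-(triisopropylsilyloxy)benzoate | CC1=CC[C@@](C)(C=C)[C@@H]([C@@H](OC(=O)c2ccc(O[Si](C(C)C)(C(C)C)C(C)C)cc2)C1)C(=O)C(C)C | intermediate
22 | (4R,5S,6S)-4-acetyl-5-isobutyryl-1,4-dimethylcyclohept-1-en-6-yl 4-(triisopropylsilyloxy)benzoate | CC1=CC[C@@](C)(C(C)=O)[C@@H]([C@@H](OC(=O)c2ccc(O[Si](C(C)C)(C(C)C)C(C)C)cc2)C1)C(=O)C(C)C | intermediate
23 | trans-fused (4R,5S,6S,8R) hydroazulene: C10 ketone, tertiary C8–OH with isopropyl, C6 4-(triisopropylsilyloxy)benzoate | CC1=CC[C@]2(C)[C@@H]([C@@H](OC(=O)c3ccc(O[Si](C(C)C)(C(C)C)C(C)C)cc3)C1)[C@](O)(C(C)C)CC2=O | intermediate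
24 | (4R,5S,6S,8R,10S) silyl-protected target: C8 and C10 diol, C6 4-(triisopropylsilyloxy)benzoate | CC1=CC[C@]2(C)[C@@H]([C@@H](OC(=O)c3ccc(O[Si](C(C)C)(C(C)C)C(C)C)cc3)C1)[C@](O)(C(C)C)C[C@@H]2O | intermediate
25 | target, (4R,5S,6S,8R,10S) | CC1=CC[C@]2(C)[C@@H]([C@@H](OC(=O)c3ccc(O)cc3)C1)[C@](O)(C(C)C)C[C@@H]2O | target

## Step count and least certain steps

Total step count: 16 (steps 6 and 9 are side branches). Longest linear sequence: 14 steps (1–5, 7, 8, 10–16).

**Step 7 (key step).** The second half is the weak point. The enolate carbon C5 is neopentyl-like and may add slowly, so that proton transfer from the enolisable aldehyde or from C7 competes and gives the plain conjugate adduct or a scrambled enolate. Poor simple diastereoselection at C8 would also cost material, because step 8 uses only the anti adduct. Enantioselection may be lower than for plain 3-methylcycloalkenones because of the second ring alkene. Fallback: setting out from 6 and 9, enolate 11 is silylated with Me3SiOTf and isolated as the trimethylsilyl enol ether F1. MeLi in THF then cleaves the O–Si bond to the regiodefined lithium enolate F2, whose aldol addition to 10 at −78 °C through the same closed transition state comes back to 13.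

**Step 11.** Acid-promoted side reactions may outrun ipso-protonation: migration of, or addition to, the trisubstituted C1=C2 alkene, a 1,3-acyl shift from O6 to the free O8, or loss of the aryl silyl ether. The 1,1-disubstituted vinylsilane gives only a primary β-silyl cation and is not especially fast. Fallback: setting out from diol 15, silicon is removed by nucleophilic activation (Bu4NF, DMSO, 80 °C; fluoride-induced protodesilylation of a vinylsilane) to the vinyl diol F3, which has no ester or aryl silyl ether at that stage. Site-selective esterification of F3 with 18 under the conditions of step 10 comes back to 20.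

**Step 14.** Ring closure may be slow, because both enolate carbons end up inside the new five-membered ring. That allows proton transfer to the C5 enolate with irreversible β-elimination of the aroyloxy group, or retro-aldol opening on warming; attack on the other face of C8 would give the epimeric carbinol. Fallback: setting out from 22, the kinetic enolate is trapped in situ (LiN(SiMe3)2, Me3SiCl, −78 °C) as the trimethylsilyl enol ether F4. The ring is then closed by an intramolecular Mukaiyama aldol addition (TiCl4, CH2Cl2, −78 °C), which runs without a free basic enolate and comes back to 23.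

**Step 10.** Acylation at O8 or at both hydroxyls, and acyl migration between O6 and O8 under DMAP, would erode the differentiation.

**Step 4 (with step 5).** The robust tert-butyldimethylsilyl ether may resist cleavage by FeCl3, or acid may open the cyclopropane by protonolysis to a methyl ketone. In step 5 either double bond of 6 can migrate into full conjugation if the medium is too basic. Fallback: setting out from 4, the silyl group is removed (Bu4NF, AcOH, THF, 0 °C) to the cyclopropanol F5. The free cyclopropanol is oxidised with FeCl3 in DMF through the iron alkoxide to the same β-keto radical, coming back to 5.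

## Further compounds

F1 | step 7 | (4R)-trimethylsilyl enol ether of the conjugate adduct, C5=C6(OSiMe3) | CC1=CC[C@@](C)(C(=C)[Si](C)(C)C)C=C(O[Si](C)(C)C)C1
F2 | step 7 | (4R)-lithium enolate of the conjugate adduct | [Li+].CC1=CC[C@@](C)(C(=C)[Si](C)(C)C)C=C([O-])C1
F3 | step 11 | (4S,5S,6S,8R)-5-(1-hydroxy-2-methylpropyl)-1,4-dimethyl-4-vinylcyclohept-1-en-6-ol | CC1=CC[C@@](C)(C=C)[C@@H]([C@@H](O)C1)[C@@H](C(C)C)O
F4 | step 14 | C9=C10 trimethylsilyl enol ether of diketone 22 | CC1=CC[C@@](C)(C(=C)O[Si](C)(C)C)[C@@H]([C@@H](OC(=O)c2ccc(O[Si](C(C)C)(C(C)C)C(C)C)cc2)C1)C(=O)C(C)C
F5 | step 4 | rac-3,6-dimethylbicyclo[4.1.0]hept-3-en-1-ol, cis-fused | CC1=CC[C@]2(C)C[C@]2(O)C1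
A1 | alternative 1 | 2-(1-ethoxyvinyl)-3-methylcyclopent-2-en-1-one | CCOC(=C)C1=C(C)CCC1=O
A2 | alternative 1 | methyl 2-diazobut-3-enoate | COC(=O)C(=[N+]=[N-])C=C
A3 | alternative 1 | dirhodium tetrakis[(S)-N-(4-dodecylbenzenesulfonyl)prolinate], Rh2(S-DOSP)4 | [Rh+2].[Rh+2].CCCCCCCCCCCCc1ccc(cc1)S(=O)(=O)N1CCC[C@H]1C([O-])=O.CCCCCCCCCCCCc1ccc(cc1)S(=O)(=O)N1CCC[C@H]1C([O-])=O.CCCCCCCCCCCCc1ccc(cc1)S(=O)(=O)N1CCC[C@H]1C([O-])=O.CCCCCCCCCCCCc1ccc(cc1)S(=O)(=O)N1CCC[C@H]1C([O-])=O
A4 | alternative 1 | bicyclic ethoxy dienoate with quaternary C4 | COC(=O)C1=CC[C@@]2(C)CCC(=O)C2=C(OCC)C1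
A5 | alternative 2 | thymoquinone | CC1=CC(=O)C(C(C)C)=CC1=O
A6 | alternative 2 | isoprene | CC(=C)C=C
A7 | alternative 2 | trans-fused C6-keto hydroazulene bis-silyl ether | CC1=CC[C@]2(C)[C@@H](C(=O)C1)[C@](O[Si](CC)(CC)CC)(C(C)C)C[C@@H]2O[Si](C)(C)C(C)(C)C
A8 | alternative 3 | hydroazulene C6 alcohol with C8 and C10 silyl ethers | CC1=CC[C@]2(C)[C@@H]([C@@H](O)C1)[C@](O[Si](CC)(CC)CC)(C(C)C)C[C@@H]2O[Si](C)(C)C(C)(C)C
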